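Side-chain carbons are numbered C1' to C36' from the quinone ring; the stereocentres are C7' (R) and C11' (S). Retrosynthesis: the quinone ring is first taken back to its 1,4-dimethoxynaphthalene, then the chain is cut at C10'–C11' into a C33 secondary tosylate and a C23 primary Grignard reagent.
Right half: cut at C1'–C2' (alkenylalane + benzylic chloride, the C2'=C3' olefin coming from a terminal alkyne) and at C4'–C5' (propargyl anion + citronellyl bromide). Left half: cut at C24'–C25' and C12'–C13' (farnesyl phenyl sulfone used twice, as its potassium derivative against a farnesyl-derived allylic bromide and as its lithium derivative against propylene oxide).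
Enabling feature: C11' is a CH(CH3) flanked only by the methylenes C10' and C12', and the nearest π-bond is C14'=C15'. C12', C11' and its methyl therefore map onto (S)-propylene oxide, and the C11'–O bond of the derived 2-alkyl tosylate can be exchanged for C11'–C10' by SN2 with inversion, without allylic or neighbouring-group interference.
Forward order: the right half is built from the citronellyl end toward the arene; the left half is built outward from farnesyl phenyl sulfone; the halves are joined at C10'–C11'; the quinone is unveiled last.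
Stereochemistry: C7' from (R)-citronellyl bromide (never touched); C11' from (S)-propylene oxide by inversion in the union; E olefins from (2E,6E)-farnesyl units, E-selective SeO2 oxidation and syn-carboalumination.

Key step: step 13

Assumption: the sulfonyl-bearing carbons made in the left-half sequence and the acetal carbon of the ozonide form as both epimers; they are not stereocentres of the target, are removed later, and are left undefined in the SMILES.

Step 1
Reactants: 1 1,4-dimethoxy-2-methylnaphthalene
Product: 2 2-(chloromethyl)-1,4-dimethoxy-3-methylnaphthalene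
Conditions: (CH2O)n, conc. aq. HCl, 1,4-dioxane, 40 °C
Reagents that add atoms: formaldehyde (as paraformaldehyde), C=O; hydrogen chloride, Cl
Why: Blanc chloromethylation, in which the electrophile attacks C3, the only unsubstituted position of the ring activated by both methoxy groups, and HCl converts the benzylic alcohol to the chloride; no stereocentre is formed.

Step 2
Reactants: 3 (R)-citronellyl bromide; 4 1-(trimethylsilyl)propyne
Product: 6 (6S)-(6,10-dimethylundec-9-en-1-yn-1-yl)trimethylsilane, via lithiated silylpropyne 5 (not isolated)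
Conditions: 4, n-BuLi, THF, −78 → −20 °C; then 3, THF/DMPU, −78 °C → rt
Reagents that add atoms: none
Why: SN2 alkylation of the propargylic lithium reagent by the primary bromide, with the silyl group steering attack through the CH2 terminus instead of the allenyl position; the stereocentre is not involved and keeps its arrangement (the descriptor changes from R to S only because the priorities change).

Step 3
Reactants: 6 (6S)-(6,10-dimethylundec-9-en-1-yn-1-yl)trimethylsilane
Product: 9 (4S)-4-methylnon-8-yn-1-ol, via ozonide 7 (not isolated), via silyl alkynol 8 (not isolated)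
Conditions: O3, CH2Cl2, −78 °C (Sudan red end point); then NaBH4, MeOH, −78 °C → rt; then K2CO3, rt
Reagents that add atoms: ozone, [O-][O+]=O
Why: Criegee ozonolysis should cleave the electron-rich trisubstituted olefin much faster than the silylated alkyne, NaBH4 reduces the ozonide to the primary alcohol, and methanolysis removes the alkynyl silyl group; no stereocentre is formed or touched.

Step 4
Reactants: 9 (4S)-4-methylnon-8-yn-1-ol
Product: 10 (6S)-9-chloro-6-methylnon-1-yne
Conditions: PPh3, N-chlorosuccinimide, CH2Cl2, 0 °C → rt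
Reagents that add atoms: N-chlorosuccinimide, O=C1CCC(=O)N1Cl
Why: Appel-type chlorination (alkoxyphosphonium ion, then SN2 displacement by chloride at the primary carbon), to which the terminal alkyne and the remote stereocentre are inert.

Step 5
Reactants: 10 (6S)-9-chloro-6-methylnon-1-yne; 2 2-(chloromethyl)-1,4-dimethoxy-3-methylnaphthalene
Product: 12 2-[(2E,7S)-10-chloro-3,7-dimethyldec-2-en-1-yl]-1,4-dimethoxy-3-methylnaphthalene, via alkenylalane 11 (not isolated)
Conditions: AlMe3 (2 equiv), Cp2ZrCl2 (0.25 equiv), ClCH2CH2Cl, 0 °C → rt; volatiles removed; then 2, Ni(cod)2 (5 mol%), PPh3 (10 mol%), THF, rt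
Reagents that add atoms: trimethylaluminium, C[Al](C)C
Why: Negishi zirconium-catalysed carboalumination adds CH3 and Al syn across the terminal alkyne with CH3 on the internal carbon, which fixes the (E)-C2'=C3' olefin, and the nickel-catalysed Negishi-type cross-coupling of the alkenylalane with the benzylic chloride then forms C1'–C2' with retention of geometry, the primary alkyl chloride being inert to zerovalent nickel–phosphine at room temperature.

Step 6
Reactants: 13 (2E,6E)-farnesyl bromide
Product: 14 (2E,6E)-farnesyl phenyl sulfone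
Conditions: PhSO2Na, DMF, rt
Reagents that add atoms: sodium benzenesulfinate, [Na+].[O-]S(=O)c1ccccc1
Why: SN2 S-alkylation of the sulfinate by the primary allylic bromide should give the sulfone without change of the (2E,6E) geometry.

Step 7
Reactants: 14 (2E,6E)-farnesyl phenyl sulfone; 15 (S)-propylene oxide
Product: 18 (2S,5E,9E)-6,10,14-trimethyl-4-(phenylsulfonyl)pentadeca-5,9,13-trien-2-yl pivalate, via lithiated sulfone 16 (not isolated), via lithium alkoxide 17 (not isolated)
Conditions: n-BuLi, THF/DMPU, −78 °C; then 15, −78 → 0 °C; then t-BuCOCl, DMAP (cat.), 0 °C → rt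
Reagents that add atoms: pivaloyl chloride, CC(C)(C)C(=O)Cl
Why: Julia-type sulfone carbanion chemistry, in which the allyl sulfone anion reacts through its α-carbon and opens the epoxide at the unsubstituted CH2 (SN2), so the carbinol carbon keeps the (S) configuration of the epoxide, and the alkoxide is acylated in the flask as in a Julia–Lythgoe sequence; the sulfonyl-bearing carbon forms as both epimers and is removed in step 11.

Step 8
Reactants: 18 (2S,5E,9E)-6,10,14-trimethyl-4-(phenylsulfonyl)pentadeca-5,9,13-trien-2-yl pivalate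
Product: 19 (2S,5E,9E,13E)-15-hydroxy-6,10,14-trimethyl-4-(phenylsulfonyl)pentadeca-5,9,13-trien-2-yl pivalate
Conditions: SeO2 (0.3 equiv), t-BuOOH (3 equiv), salicylic acid (0.1 equiv), CH2Cl2, 0 °C → rt
Reagents that add atoms: selenium dioxide (catalytic oxygen carrier), O=[Se]=O; tert-butyl hydroperoxide (terminal oxidant), CC(C)(C)OO
Why: Riley-type SeO2 allylic oxidation (ene reaction, then [2,3]-sigmatropic shift) should hydroxylate the (E)-methyl group of the terminal isopropylidene, the most electron-rich and least hindered olefin, to give the (E)-allylic alcohol, while the olefin next to the sulfonyl group is deactivated.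

Step 9
Reactants: 19 (2S,5E,9E,13E)-15-hydroxy-6,10,14-trimethyl-4-(phenylsulfonyl)pentadeca-5,9,13-trien-2-yl pivalate
Product: 20 (2S,5E,9E,13E)-15-bromo-6,10,14-trimethyl-4-(phenylsulfonyl)pentadeca-5,9,13-trien-2-yl pivalate
Conditions: CBr4, PPh3, CH2Cl2, 0 °C
Reagents that add atoms: carbon tetrabromide, BrC(Br)(Br)Br
Why: Appel bromination (SN2 of bromide on the primary allylic alkoxyphosphonium ion) runs under neutral conditions and should proceed without allylic transposition or loss of the 13E geometry.

Step 10
Reactants: 14 (2E,6E)-farnesyl phenyl sulfone; 20 (2S,5E,9E,13E)-15-bromo-6,10,14-trimethyl-4-(phenylsulfonyl)pentadeca-5,9,13-trien-2-yl pivalate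
Product: 22 (2S,5E,9E,13E,17E,21E)-6,10,14,18,22,26-hexamethyl-4,16-bis(phenylsulfonyl)heptacosa-5,9,13,17,21,25-hexaen-2-yl pivalate, via potassiated sulfone 21 (not isolated)
Conditions: 14 (1.3 equiv), KN(SiMe3)2 (1.2 equiv), THF, −78 °C; then 20 (1.0 equiv), −78 → −40 °C
Reagents that add atoms: none
Why: Julia-type sulfone alkylation (Biellmann coupling), in which the silylamide base, which cannot add to the pivalate or undergo halogen–metal exchange with the bromide as an alkyllithium could, converts 14 into its potassium α-sulfonyl carbanion, and this loose ion pair displaces the primary allylic bromide by SN2 at low temperature and so forms C24'–C25' without touching any olefin, the hindered pivalate and the less acidic secondary α-sulfonyl C–H of the bromide being spared because the base is used in deficiency relative to 14; the second sulfonyl-bearing carbon forms as both epimers.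

Step 11
Reactants: 22 (2S,5E,9E,13E,17E,21E)-6,10,14,18,22,26-hexamethyl-4,16-bis(phenylsulfonyl)heptacosa-5,9,13,17,21,25-hexaen-2-yl pivalate
Product: 23 (2S,5E,9E,13E,17E,21E)-6,10,14,18,22,26-hexamethylheptacosa-5,9,13,17,21,25-hexaen-2-ol
Conditions: PdCl2(dppp) (10 mol%), LiEt3BH (8 equiv), THF, 0 °C → rt
Reagents that add atoms: none
Why: Tsuji–Trost-type reductive desulfonylation, in which zerovalent palladium ionises each allylic sulfone to a π-allyl complex and hydride is delivered to the less substituted terminus (the former sulfonyl carbon), which should keep the position and E geometry of both flanking olefins, while the same hydride cleaves the pivalate to free the (S)-alcohol.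

Step 12
Reactants: 23 (2S,5E,9E,13E,17E,21E)-6,10,14,18,22,26-hexamethylheptacosa-5,9,13,17,21,25-hexaen-2-ol
Product: 24 (2S,5E,9E,13E,17E,21E)-6,10,14,18,22,26-hexamethylheptacosa-5,9,13,17,21,25-hexaen-2-yl 4-methylbenzenesulfonate
Conditions: TsCl, DMAP, pyridine, CH2Cl2, 0 °C → rt
Reagents that add atoms: p-toluenesulfonyl chloride, Cc1ccc(cc1)S(Cl)(=O)=O
Why: O-sulfonylation of the secondary alcohol breaks no bond at the stereocentre, so the (S) configuration is carried into the leaving group.

Step 13
Reactants: 12 2-[(2E,7S)-10-chloro-3,7-dimethyldec-2-en-1-yl]-1,4-dimethoxy-3-methylnaphthalene; 24 (2S,5E,9E,13E,17E,21E)-6,10,14,18,22,26-hexamethylheptacosa-5,9,13,17,21,25-hexaen-2-yl 4-methylbenzenesulfonate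
Product: 26 1,4-dimethoxy-2-methyl-3-[(2E,7R,11S,14E,18E,22E,26E,30E)-3,7,11,15,19,23,27,31,35-nonamethylhexatriaconta-2,14,18,22,26,30,34-heptaen-1-yl]naphthalene, via Grignard reagent 25 (not isolated)
Conditions: 12 (1.5 equiv), Mg, THF, 50 °C; then 24 (1.0 equiv), CuI (10 mol%), TMEDA (1.5 equiv), LiOMe (1 equiv), THF, 0 °C
Reagents that add atoms: none
Why: The Grignard reagent 25 transmetalates to an alkylcopper species that attacks C11' of tosylate 24 from the face opposite the sulfonate (SN2-type oxidative addition, then reductive elimination), forming the C10'–C11' bond and uniting the C23 and C33 halves. The closest known reaction type is the copper-catalysed Kumada-type cross-coupling of unactivated secondary alkyl tosylates with alkyl Grignard reagents, which proceeds with inversion. No ring is closed. The only new stereocentre, C11', is controlled by the substrate: inversion turns the (S)-carbinol carbon derived from (S)-propylene oxide into the (11'S) methyl-branched centre (the descriptor stays S because the priorities change), while C7' is remote and untouched. The step needs substitution to outrun E2 elimination and attack at sulfur; this is favoured by the low basicity of the organocopper at 0 °C, the unbranched primary nucleophile, and the fact that C11' is flanked only by CH3 and two CH2 groups, with the nearest olefin (C14'=C15') too far away to give an allylic cation or a fast radical ring closure. The trisubstituted olefins and the aryl methyl ethers should be inert to the organocopper species.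

Step 14
Reactants: 26 1,4-dimethoxy-2-methyl-3-[(2E,7R,11S,14E,18E,22E,26E,30E)-3,7,11,15,19,23,27,31,35-nonamethylhexatriaconta-2,14,18,22,26,30,34-heptaen-1-yl]naphthalene
Product: 27 2-methyl-3-[(2E,7R,11S,14E,18E,22E,26E,30E)-3,7,11,15,19,23,27,31,35-nonamethylhexatriaconta-2,14,18,22,26,30,34-heptaen-1-yl]naphthalene-1,4-dione (CNP0265071.1)
Conditions: (NH4)2Ce(NO3)6, MeCN/CH2Cl2/H2O, 0 °C
Reagents that add atoms: water, O
Why: Oxidative demethylation of the 1,4-dimethoxyarene, in which two single-electron oxidations by tetravalent cerium and attack of water at the methoxy-bearing carbons release methanol and give the 1,4-quinone, the electron-rich arene being oxidised far more readily than the isolated trisubstituted olefins; no stereocentre is affected.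

Compound list
1 | 1,4-dimethoxy-2-methylnaphthalene | COc1cc(C)c(OC)c2ccccc12 | starting material
2 | 2-(chloromethyl)-1,4-dimethoxy-3-methylnaphthalene | COc1c(CCl)c(C)c(OC)c2ccccc12 | intermediate
3 | (R)-citronellyl bromide, (6R)-8-bromo-2,6-dimethyloct-2-ene | BrCC[C@H](C)CCC=C(C)C | starting material
4 | 1-(trimethylsilyl)propyne | CC#C[Si](C)(C)C | starting material
5 | 3-lithio-1-(trimethylsilyl)propyne (formed in the flask) | [Li]CC#C[Si](C)(C)C | intermediate
6 | (6S)-(6,10-dimethylundec-9-en-1-yn-1-yl)trimethylsilane | C[Si](C)(C)C#CCCC[C@H](C)CCC=C(C)C | intermediate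
7 | ozonide of 6, 3,3-dimethyl-5-[(3S)-3-methyl-8-(trimethylsilyl)oct-7-yn-1-yl]-1,2,4-trioxolane, both epimers at the ring CH (formed in the flask) | CC1(C)OOC(CC[C@@H](C)CCCC#C[Si](C)(C)C)O1 | intermediate
8 | (4S)-4-methyl-9-(trimethylsilyl)non-8-yn-1-ol (formed in the flask) | OCCC[C@@H](C)CCCC#C[Si](C)(C)C | intermediate
9 | (4S)-4-methylnon-8-yn-1-ol | OCCC[C@@H](C)CCCC#C | intermediate
10 | (6S)-9-chloro-6-methylnon-1-yne | ClCCC[C@@H](C)CCCC#C | intermediate
11 | [(1E,6S)-9-chloro-2,6-dimethylnon-1-en-1-yl]dimethylalumane (formed in the flask) | ClCCC[C@@H](C)CCC/C(C)=C/[Al](C)C | intermediate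
12 | 2-[(2E,7S)-10-chloro-3,7-dimethyldec-2-en-1-yl]-1,4-dimethoxy-3-methylnaphthalene | ClCCC[C@@H](C)CCC/C(C)=C/Cc1c(C)c(OC)c2ccccc2c1OC | intermediate
13 | (2E,6E)-farnesyl bromide, (2E,6E)-1-bromo-3,7,11-trimethyldodeca-2,6,10-triene | CC(C)=CCC/C(C)=C/CC/C(C)=C/CBr | starting material
14 | (2E,6E)-farnesyl phenyl sulfone, {[(2E,6E)-3,7,11-trimethyldodeca-2,6,10-trien-1-yl]sulfonyl}benzene | CC(C)=CCC/C(C)=C/CC/C(C)=C/CS(=O)(=O)c1ccccc1 | intermediate
15 | (S)-propylene oxide, (S)-2-methyloxirane | C[C@H]1CO1 | starting material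
16 | [(2E,6E)-3,7,11-trimethyl-1-(phenylsulfonyl)dodeca-2,6,10-trien-1-yl]lithium (formed in the flask) | CC(C)=CCC/C(C)=C/CC/C(C)=C/C([Li])S(=O)(=O)c1ccccc1 | intermediate
17 | lithium (2S,5E,9E)-6,10,14-trimethyl-4-(phenylsulfonyl)pentadeca-5,9,13-trien-2-olate, both C4 epimers (formed in the flask) | CC(C)=CCC/C(C)=C/CC/C(C)=C/C(C[C@H](C)O[Li])S(=O)(=O)c1ccccc1 | intermediate
18 | (2S,5E,9E)-6,10,14-trimethyl-4-(phenylsulfonyl)pentadeca-5,9,13-trien-2-yl pivalate, both C4 epimers | CC(C)=CCC/C(C)=C/CC/C(C)=C/C(C[C@H](C)OC(=O)C(C)(C)C)S(=O)(=O)c1ccccc1 | intermediate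
19 | (2S,5E,9E,13E)-15-hydroxy-6,10,14-trimethyl-4-(phenylsulfonyl)pentadeca-5,9,13-trien-2-yl pivalate, both C4 epimers | OC/C(C)=C/CC/C(C)=C/CC/C(C)=C/C(C[C@H](C)OC(=O)C(C)(C)C)S(=O)(=O)c1ccccc1 | intermediate
20 | (2S,5E,9E,13E)-15-bromo-6,10,14-trimethyl-4-(phenylsulfonyl)pentadeca-5,9,13-trien-2-yl pivalate, both C4 epimers | BrC/C(C)=C/CC/C(C)=C/CC/C(C)=C/C(C[C@H](C)OC(=O)C(C)(C)C)S(=O)(=O)c1ccccc1 | intermediate
21 | [(2E,6E)-3,7,11-trimethyl-1-(phenylsulfonyl)dodeca-2,6,10-trien-1-yl]potassium (formed in the flask) | CC(C)=CCC/C(C)=C/CC/C(C)=C/C([K])S(=O)(=O)c1ccccc1 | intermediate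
22 | (2S,5E,9E,13E,17E,21E)-6,10,14,18,22,26-hexamethyl-4,16-bis(phenylsulfonyl)heptacosa-5,9,13,17,21,25-hexaen-2-yl pivalate, epimers at C4 and C16 | CC(C)=CCC/C(C)=C/CC/C(C)=C/C(S(=O)(=O)c1ccccc1)C/C(C)=C/CC/C(C)=C/CC/C(C)=C/C(C[C@H](C)OC(=O)C(C)(C)C)S(=O)(=O)c1ccccc1 | intermediate
23 | (2S,5E,9E,13E,17E,21E)-6,10,14,18,22,26-hexamethylheptacosa-5,9,13,17,21,25-hexaen-2-ol | CC(C)=CCC/C(C)=C/CC/C(C)=C/CC/C(C)=C/CC/C(C)=C/CC/C(C)=C/CC[C@H](C)O | intermediate
24 | (2S,5E,9E,13E,17E,21E)-6,10,14,18,22,26-hexamethylheptacosa-5,9,13,17,21,25-hexaen-2-yl 4-methylbenzenesulfonate | CC(C)=CCC/C(C)=C/CC/C(C)=C/CC/C(C)=C/CC/C(C)=C/CC/C(C)=C/CC[C@H](C)OS(=O)(=O)c1ccc(C)cc1 | intermediate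
25 | [(4S,8E)-10-(1,4-dimethoxy-3-methylnaphthalen-2-yl)-4,8-dimethyldec-8-en-1-yl]magnesium chloride (formed in the flask) | Cl[Mg]CCC[C@@H](C)CCC/C(C)=C/Cc1c(C)c(OC)c2ccccc2c1OC | intermediate
26 | 1,4-dimethoxy-2-methyl-3-[(2E,7R,11S,14E,18E,22E,26E,30E)-3,7,11,15,19,23,27,31,35-nonamethylhexatriaconta-2,14,18,22,26,30,34-heptaen-1-yl]naphthalene | CC(C)=CCC/C(C)=C/CC/C(C)=C/CC/C(C)=C/CC/C(C)=C/CC/C(C)=C/CC[C@@H](C)CCC[C@@H](C)CCC/C(C)=C/Cc1c(C)c(OC)c2ccccc2c1OC | intermediate
27 | 2-methyl-3-[(2E,7R,11S,14E,18E,22E,26E,30E)-3,7,11,15,19,23,27,31,35-nonamethylhexatriaconta-2,14,18,22,26,30,34-heptaen-1-yl]naphthalene-1,4-dione | CC(C)=CCC/C(C)=C/CC/C(C)=C/CC/C(C)=C/CC/C(C)=C/CC/C(C)=C/CC[C@@H](C)CCC[C@@H](C)CCC/C(C)=C/CC1=C(C)C(=O)c2ccccc2C1=O | target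

Total step count: 14.
Longest linear sequence: 9 steps (steps 6 to 14, from 13 to 27).

Steps most likely to fail

Step 13. E2 elimination of the secondary tosylate and attack of the Grignard reagent at sulfur may outrun the copper-mediated substitution, or turnover of the hindered alkylcopper may be slow. The fallback replaces the organocopper by a stabilised carbanion; it sets out from 12 and 24 and comes back at 26. Chloride 12 is heated with PhSO2Na and NaI (cat.) in DMF to give the right-half phenyl sulfone F1. Its α-lithio derivative (n-BuLi, THF/DMPU, −78 °C) is alkylated by tosylate 24 with inversion at C11' to give the C10'-sulfonylated coupling product F2 (both C10' epimers). Reductive desulfonylation with 6% Na/Hg and Na2HPO4 in MeOH/THF then gives 26.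

Step 8. Oxidation may also take place at the internal olefins, may run on to the enal, or may stall at low conversion. The fallback builds the terminal allylic alcohol by cleavage and olefination instead of C–H oxidation; it sets out from 18 and comes back at 19. NBS in aqueous THF at 0 °C should add selectively to the terminal olefin to give the terminal bromohydrin F3. K2CO3 in MeOH closes it to the terminal epoxide F4. H5IO6 in THF/Et2O cleaves the epoxide, with loss of acetone, to the trisnor aldehyde F5. Wittig reaction with the stabilised ylide Ph3P=C(CH3)CHO gives the (E)-enal F6, and NaBH4 in MeOH at 0 °C reduces it to 19.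

Step 5. Carbometalation may be incomplete or not fully regioselective, and the nickel step may suffer from methyl transfer by residual AlMe3, homocoupling of the benzylic chloride, or oxidative addition into the alkyl chloride. The fallback reverses the polarity of the coupling; it sets out from 10 and 2 and comes back at 12. Alkyne 10 is carboaluminated as in step 5 (via 11) and the alane is quenched with I2 to give the (E)-alkenyl iodide F7. Chloride 2 is converted with Zn dust and LiCl in THF into the benzylic zinc chloride F8. Negishi coupling of F7 with F8, catalysed by Pd(PPh3)4 in THF at rt, gives 12.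

Further compounds
F1 | step 13 | 1,4-dimethoxy-2-methyl-3-[(2E,7S)-3,7-dimethyl-10-(phenylsulfonyl)dec-2-en-1-yl]naphthalene | O=S(=O)(CCC[C@@H](C)CCC/C(C)=C/Cc1c(C)c(OC)c2ccccc2c1OC)c1ccccc1
F2 | step 13 | compound 26 carrying a phenylsulfonyl group on C10', both C10' epimers, with C7' and C11' arranged as in 26 | CC(C)=CCC/C(C)=C/CC/C(C)=C/CC/C(C)=C/CC/C(C)=C/CC/C(C)=C/CC[C@@H](C)C(CC[C@@H](C)CCC/C(C)=C/Cc1c(C)c(OC)c2ccccc2c1OC)S(=O)(=O)c1ccccc1
F3 | step 8 | (2S,5E,9E)-13-bromo-14-hydroxy-6,10,14-trimethyl-4-(phenylsulfonyl)pentadeca-5,9-dien-2-yl pivalate, epimers at C4 and C13 | CC(C)(O)C(Br)CC/C(C)=C/CC/C(C)=C/C(C[C@H](C)OC(=O)C(C)(C)C)S(=O)(=O)c1ccccc1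
F4 | step 8 | (2S,5E,9E)-13,14-epoxy-6,10,14-trimethyl-4-(phenylsulfonyl)pentadeca-5,9-dien-2-yl pivalate, epimers at C4 and C13 | CC1(C)OC1CC/C(C)=C/CC/C(C)=C/C(C[C@H](C)OC(=O)C(C)(C)C)S(=O)(=O)c1ccccc1
F5 | step 8 | (2S,5E,9E)-6,10-dimethyl-13-oxo-4-(phenylsulfonyl)trideca-5,9-dien-2-yl pivalate, both C4 epimers | O=CCC/C(C)=C/CC/C(C)=C/C(C[C@H](C)OC(=O)C(C)(C)C)S(=O)(=O)c1ccccc1
F6 | step 8 | (2S,5E,9E,13E)-6,10,14-trimethyl-15-oxo-4-(phenylsulfonyl)pentadeca-5,9,13-trien-2-yl pivalate, both C4 epimers | O=C/C(C)=C/CC/C(C)=C/CC/C(C)=C/C(C[C@H](C)OC(=O)C(C)(C)C)S(=O)(=O)c1ccccc1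
F7 | step 5 | (1E,6S)-9-chloro-1-iodo-2,6-dimethylnon-1-ene | ClCCC[C@@H](C)CCC/C(C)=C/I
F8 | step 5 | [(1,4-dimethoxy-3-methylnaphthalen-2-yl)methyl]zinc chloride | Cl[Zn]Cc1c(C)c(OC)c2ccccc2c1OC
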